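**Plan**

1. Retrosynthesis: the two acetates and the C13/C14 oxygens go back to the E-allylic alcohol ent-labda-7,13-dien-15-ol; C7=C8 goes back to a C7 ketone; one C4 methyl goes back to a formyl group.
2. Ring A (C1–C5, C10) is then cut at C3–C4 and C5–C10. These two bonds flank the C4–C5 unit and C5/C10 are joined through the four ring-B carbons C6–C9, which is the retron of an intramolecular [4+2] cycloaddition of a 2,8,10-undecatrienal (diene C10=C1–C2=C3, dienophile C4=C5 carrying CHO).
3. Carbon sources: geraniol (C1, C9–C16, C20), ethynyltrimethylsilane (C2, C3), propanoic anhydride (C7, C8, C17), tiglic aldehyde (C4–C6 and both C4 carbons).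
4. Forward: geraniol → C1 aldehyde → alkynyl carbinol → Ireland–Claisen → vinylogous aldol → semi-hydrogenation → Diels–Alder (rings A and B together) → CHO to CH3, ring-A hydrogenation, C7 ketone/enol triflate/reduction → desilylation, epoxidation, Payne opening, diacetylation.
5. Stereochemistry: C1 carbinol by ligand control, transferred to C8/C9 in the chair Claisen; C7 by Felkin–Anh addition; C4, C5, C10 relayed from C7–C9 in the endo, chair-tether cycloaddition; C13/C14 from L-(+)-tartrate epoxidation with inversion at C14.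

Key step: step 11

Remark: locants C1–C20 are the labdane numbers of the target (C17 on C8, C18/C19 on C4, C20 on C10).
Assumption: (R,R)-ProPhenol is taken to deliver the alkyne to the Re face of aldehyde 4 to give the (3S)-carbinol; if the sense proves opposite, the (S,S)-ligand is used with no other change.

**Route**

Step 1
Reactants: 1 geraniol
Product: 2 geranyl tert-butyldiphenylsilyl ether
Conditions: t-BuPh2SiCl, imidazole, DMF, 0 °C → rt
Reagents that add atoms: tert-butyl(chloro)diphenylsilane, CC(C)(C)[Si](Cl)(c1ccccc1)c1ccccc1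
Why: Routine silylation of the primary allylic alcohol gives an ether that should survive the bases, hydrides and Lewis acids used up to step 16 and is removed by fluoride in step 17.

Step 2
Reactants: 2 geranyl tert-butyldiphenylsilyl ether
Product: 4 (2E,6E)-8-[tert-butyl(diphenyl)silyl]oxy-2,6-dimethylocta-2,6-dienal, via allylic alcohol 3 (not isolated)
Conditions: SeO2 (cat.), t-BuOOH, salicylic acid (cat.), CH2Cl2, rt; then MnO2, CH2Cl2, rt
Reagents that add atoms: tert-butyl hydroperoxide, CC(C)(C)OO
Why: SeO2 allylic oxidation (ene reaction then [2,3] shift) should select the E-methyl of the electron-rich distal alkene, the proximal alkene being deactivated by the allylic silyloxy group, and MnO2 takes the allylic alcohol on to the enal.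

Step 3
Reactants: 4 (2E,6E)-8-[tert-butyl(diphenyl)silyl]oxy-2,6-dimethylocta-2,6-dienal; 5 ethynyltrimethylsilane
Product: 6 (3S,4E,8E)-10-[tert-butyl(diphenyl)silyl]oxy-4,8-dimethyl-1-(trimethylsilyl)deca-4,8-dien-1-yn-3-ol
Conditions: Me2Zn, (R,R)-ProPhenol (cat.), Ph3P=O (cat.), toluene, 0 °C; aq. NH4Cl
Reagents that add atoms: none
Why: Dinuclear zinc–ProPhenol catalysed asymmetric alkynylation of an α-substituted enal should deliver the alkynylzinc to one aldehyde face and set the C1 carbinol as S.

Step 4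
Reactants: 6 (3S)-alkynyl carbinol; 7 propanoic anhydride
Product: 8 (3S,4E,8E)-10-[tert-butyl(diphenyl)silyl]oxy-4,8-dimethyl-1-(trimethylsilyl)deca-4,8-dien-1-yn-3-yl propanoate
Conditions: Et3N, DMAP (cat.), CH2Cl2, 0 °C → rt
Reagents that add atoms: none
Why: DMAP-catalysed acylation of the secondary alcohol installs the three carbons C7, C8 and C17 without touching the stereocentre.

Step 5
Reactants: 8 (3S)-propanoate
Product: 11 (2R,3R,4E)-3-[(3E)-5-[tert-butyl(diphenyl)silyl]oxy-3-methylpent-3-en-1-yl]-2,4-dimethylhept-4-en-6-ynoic acid, via silyl ketene acetal 9 (not isolated), via trimethylsilyl ester 10 (not isolated)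
Conditions: LiN(iPr)2, THF/DMPU, −78 °C; Me3SiCl, Et3N, −78 → 40 °C; then NaOH, MeOH/H2O, rt; aq. HCl
Reagents that add atoms: none
Why: Ireland–Claisen rearrangement in which enolization in THF/DMPU should favour the Z-silyl ketene acetal, and the chair with the alkynyl group equatorial should transfer the C1 configuration to C9 (R), make the C8 methyl centre syn (R) and form the E C10=C1 alkene; the shift through the alkene is expected to outrun that through the silylalkyne, and the basic work-up cleaves the silyl ester and the alkynyl silyl group.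

Step 6
Reactants: 11 (2R,3R)-enynoic acid
Product: 12 (2R,3R,4E)-3-[(3E)-5-[tert-butyl(diphenyl)silyl]oxy-3-methylpent-3-en-1-yl]-2,4-dimethylhept-4-en-6-yn-1-ol
Conditions: LiAlH4, THF, 0 °C → rt; aq. NaOH work-up
Reagents that add atoms: none
Why: LiAlH4 reduces the acid to the primary alcohol while the alkenes, the terminal alkyne (present as its acetylide) and the silyl ether are inert at this temperature.

Step 7
Reactants: 12 (2R,3R)-enynol
Product: 13 (2R,3R,4E)-3-[(3E)-5-[tert-butyl(diphenyl)silyl]oxy-3-methylpent-3-en-1-yl]-2,4-dimethylhept-4-en-6-ynal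
Conditions: Dess–Martin periodinane, NaHCO3, CH2Cl2, 0 °C → rt
Reagents that add atoms: none
Why: Buffered Dess–Martin oxidation should give the α-branched aldehyde without epimerizing C8.

Step 8
Reactants: 14 (E)-2-methylbut-2-enal (tiglic aldehyde)
Product: 15 tert-butyldimethyl[(2-methylbuta-1,3-dien-1-yl)oxy]silane (C1=C2 geometry not fixed, both isomers serve)
Conditions: t-BuMe2SiOTf, Et3N, Et2O, 0 °C → rt
Reagents that add atoms: tert-butyldimethylsilyl trifluoromethanesulfonate, CC(C)(C)[Si](C)(C)OS(=O)(=O)C(F)(F)F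
Why: Soft enolization of the enal by γ-deprotonation gives the 1-silyloxy diene needed as the vinylogous nucleophile.

Step 9
Reactants: 13 (2R,3R)-enynal; 15 silyl dienol ether
Product: 16 (2E,5R,6R,7R,8E)-7-[(3E)-5-[tert-butyl(diphenyl)silyl]oxy-3-methylpent-3-en-1-yl]-5-hydroxy-2,6,8-trimethylundeca-2,8-dien-10-ynal
Conditions: BF3·OEt2, CH2Cl2, −78 °C; aq. NaHCO3
Reagents that add atoms: none
Why: Vinylogous Mukaiyama aldol reaction in which the dienol ether attacks through its terminal carbon to give the E 2-methyl enal directly, and Felkin–Anh addition anti to the C9 branch should give the 7R alcohol, a centre that serves only as an oxygen handle and is destroyed in step 14.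

Step 10
Reactants: 16 hydroxy enynal
Product: 17 (2E,5R,6R,7R,8E)-7-[(3E)-5-[tert-butyl(diphenyl)silyl]oxy-3-methylpent-3-en-1-yl]-5-hydroxy-2,6,8-trimethylundeca-2,8,10-trienal
Conditions: H2 (1 atm), Pd/CaCO3 poisoned with Pb(OAc)2 (Lindlar catalyst), quinoline, EtOAc, rt
Reagents that add atoms: none
Why: Lindlar semi-hydrogenation of the terminal alkyne gives the E diene with C9 outside and C20 inside, while the trisubstituted alkenes and the enal are not reduced on the poisoned catalyst.

Step 11
Reactants: 17 hydroxy trienal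
Product: 18 trans-fused Diels–Alder adduct (4S,5S,7R,8R,9R,10S): C1=C2 in ring A, CHO and CH3 on C4 (CHO equatorial, cis to H5), H5 trans to CH3-10, OH-7, CH3-8 and the C9 side chain all equatorial, side chain cis to CH3-10
Conditions: Me2AlCl (2.5 equiv), CH2Cl2, −78 → 0 °C; then H2O
Reagents that add atoms: none
Why: Me2AlCl first turns the C7 hydroxyl into an aluminium alkoxide and then binds the aldehyde, lowering the enal LUMO so that the C10=C1–C2=C3 diene adds across C4=C5 in a concerted, asynchronous [4+2] cycloaddition with C5–C10 bonding ahead of C3–C4; the closest known reaction type is the Lewis acid-promoted intramolecular Diels–Alder reaction of (2E,8E)-2,8,10-undecatrienals to trans-fused octalins. Ring A (C1–C5, C10) is closed as the six-membered cycloadduct ring, and ring B (C5–C10) is closed at the same time by the C5–C10 bond across the four-carbon tether C6–C9, which should adopt a chair. C5 and C10 are set trans because the E dienophile reacts with the aluminium-bound formyl group endo and the tether exo on the E diene, and C4 is set by the same suprafacial addition (CHO stays cis to H5; this centre disappears in step 12). The absolute sense at C5 and C10 is relayed from the tether: with the C7 oxygen, the C8 methyl and the C9 side chain all equatorial in the chair, the dienophile should add to the diene face anti to the side chain, which places C11 cis to C20. The step needs endo selectivity, π-facial selectivity and chemoselectivity; the first is secured by Lewis-acid complexation of the E formyl group, the second by the three equatorial tether substituents, and the third because the C13=C14 alkene is neither conjugated nor activated.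

Step 12
Reactants: 18 formyl adduct
Product: 20 (5R,7R,8R,9R,10S)-gem-dimethyl diene alcohol (C4 now carries two methyls; C1=C2 and C13=C14 retained), via tosylhydrazone 19 (not isolated)
Conditions: TsNHNH2, THF, rt; then catecholborane, CHCl3, 0 °C; NaOAc·3H2O, 60 °C
Reagents that add atoms: none
Why: The non-enolizable aldehyde condenses with tosylhydrazide and hydride reduction of the hydrazone gives a diazene that loses N2 (a mild Wolff–Kishner-type deoxygenation), so the activating formyl group becomes the second C4 methyl under conditions that spare the silyl ether, the alcohol and the alkenes.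

Step 13
Reactants: 20 gem-dimethyl diene alcohol
Product: 21 (5R,7R,8R,9R,10S)-15-[tert-butyl(diphenyl)silyl]oxy-ent-labd-13E-en-7-ol (ring A saturated, OH-7 and CH3-8 equatorial)
Conditions: H2 (1 atm), RhCl(PPh3)3 (cat.), benzene/EtOH, rt
Reagents that add atoms: none
Why: RhCl(PPh3)3 hydrogenates the cis-disubstituted C1=C2 alkene far faster than the trisubstituted C13=C14 alkene, so ring A should be saturated selectively.

Step 14
Reactants: 21 C7 alcohol
Product: 22 (5R,8R,9R,10S)-15-[tert-butyl(diphenyl)silyl]oxy-ent-labd-13E-en-7-one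
Conditions: Dess–Martin periodinane, NaHCO3, CH2Cl2, rt
Reagents that add atoms: none
Why: Oxidation of the secondary alcohol gives the C7 ketone that serves as the handle for the C7=C8 alkene.

Step 15
Reactants: 22 C7 ketone
Product: 24 (5R,9S,10R)-15-[tert-butyl(diphenyl)silyl]oxy-ent-labda-7,13E-dien-7-yl trifluoromethanesulfonate, via trimethylsilyl enol ether 23 (not isolated)
Conditions: i-Pr2NMgBr, Et2O, 25 °C; Me3SiCl, Et3N, HMPA; then MeLi, THF, 0 °C; PhNTf2, −78 → 0 °C
Reagents that add atoms: N-phenylbis(trifluoromethanesulfonimide), O=S(=O)(N(c1ccccc1)S(=O)(=O)C(F)(F)F)C(F)(F)F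
Why: Equilibrating enolization with the magnesium amide should give the more substituted C7=C8 silyl enol ether, from which MeLi regenerates that enolate regiospecifically for trapping as the enol triflate.

Step 16
Reactants: 24 enol triflate
Product: 25 (5R,9R,10R)-15-[tert-butyl(diphenyl)silyl]oxy-ent-labda-7,13E-diene
Conditions: Pd(OAc)2 (cat.), PPh3, HCO2H, n-Bu3N, DMF, 60 °C
Reagents that add atoms: none
Why: Palladium-catalysed formate reduction of the enol triflate (oxidative addition, formate exchange, decarboxylation, reductive elimination) replaces the triflate by hydrogen without moving the double bond.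

Step 17
Reactants: 25 silyl ether
Product: 26 (5R,9R,10R)-ent-labda-7,13E-dien-15-ol
Conditions: Bu4NF, THF, 0 °C → rt
Reagents that add atoms: none
Why: Fluoride cleaves the silyl ether and releases the allylic alcohol needed to direct the epoxidation.

Step 18
Reactants: 26 allylic alcohol
Product: 27 (13S,14S)-13,14-epoxy-ent-labd-7-en-15-ol
Conditions: Ti(OiPr)4, L-(+)-diethyl tartrate, t-BuOOH, 4 Å molecular sieves, CH2Cl2, −20 °C
Reagents that add atoms: tert-butyl hydroperoxide, CC(C)(C)OO
Why: Sharpless asymmetric epoxidation acts only on the alkene of the titanium-bound allylic alcohol, so C7=C8 is untouched, and L-(+)-tartrate should give the (13S,14S)-epoxide by reagent control.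

Step 19
Reactants: 27 epoxy alcohol
Product: 29 (13S,14R)-ent-labd-7-ene-13,14,15-triol, via terminal epoxide 28 (not isolated)
Conditions: NaOH (0.5 M), t-BuOH/H2O, 75 °C
Reagents that add atoms: water, O
Why: Payne rearrangement, in which the C15 alkoxide opens the epoxide at C14 with inversion and hydroxide then opens the resulting terminal epoxide at primary C15, so C13 keeps its configuration and C14 becomes R.

Step 20
Reactants: 29 triol
Product: 30 (5R,9R,10R,13S,14R)-ent-labd-7-ene-13,14,15-triol 14,15-diacetate (target)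
Conditions: Ac2O, pyridine, rt
Reagents that add atoms: acetic anhydride, CC(=O)OC(C)=O
Why: Acetylation under these conditions should esterify the primary and secondary hydroxyls and leave the hindered tertiary C13 hydroxyl free.

**Compound list**

1 | geraniol | CC(C)=CCC/C(C)=C/CO | starting material
2 | geranyl tert-butyldiphenylsilyl ether | CC(C)=CCC/C(C)=C/CO[Si](c1ccccc1)(c1ccccc1)C(C)(C)C | intermediate
3 | (2E,6E)-8-[tert-butyl(diphenyl)silyl]oxy-2,6-dimethylocta-2,6-dien-1-ol | OC/C(C)=C/CC/C(C)=C/CO[Si](c1ccccc1)(c1ccccc1)C(C)(C)C | intermediate (not isolated)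
4 | (2E,6E)-8-[tert-butyl(diphenyl)silyl]oxy-2,6-dimethylocta-2,6-dienal | O=C/C(C)=C/CC/C(C)=C/CO[Si](c1ccccc1)(c1ccccc1)C(C)(C)C | intermediate
5 | ethynyltrimethylsilane | C#C[Si](C)(C)C | starting material
6 | (3S,4E,8E)-10-[tert-butyl(diphenyl)silyl]oxy-4,8-dimethyl-1-(trimethylsilyl)deca-4,8-dien-1-yn-3-ol | C[Si](C)(C)C#C[C@@H](O)/C(C)=C/CC/C(C)=C/CO[Si](c1ccccc1)(c1ccccc1)C(C)(C)C | intermediate
7 | propanoic anhydride | CCC(=O)OC(=O)CC | starting material
8 | (3S)-propanoate of 6 | CCC(=O)O[C@H](C#C[Si](C)(C)C)/C(C)=C/CC/C(C)=C/CO[Si](c1ccccc1)(c1ccccc1)C(C)(C)C | intermediate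
9 | (Z)-O-trimethylsilyl ketene acetal of 8 | C/C=C(\O[Si](C)(C)C)O[C@H](C#C[Si](C)(C)C)/C(C)=C/CC/C(C)=C/CO[Si](c1ccccc1)(c1ccccc1)C(C)(C)C | intermediate (not isolated)
10 | trimethylsilyl (2R,3R,4E)-3-[(3E)-5-silyloxy-3-methylpent-3-en-1-yl]-2,4-dimethyl-7-(trimethylsilyl)hept-4-en-6-ynoate | C[Si](C)(C)OC(=O)[C@H](C)[C@@H](CC/C(C)=C/CO[Si](c1ccccc1)(c1ccccc1)C(C)(C)C)/C(C)=C/C#C[Si](C)(C)C | intermediate (not isolated)
11 | (2R,3R,4E)-3-[(3E)-5-[tert-butyl(diphenyl)silyl]oxy-3-methylpent-3-en-1-yl]-2,4-dimethylhept-4-en-6-ynoic acid | OC(=O)[C@H](C)[C@@H](CC/C(C)=C/CO[Si](c1ccccc1)(c1ccccc1)C(C)(C)C)/C(C)=C/C#C | intermediate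
12 | (2R,3R,4E)-enynol (primary alcohol of 11) | OC[C@H](C)[C@@H](CC/C(C)=C/CO[Si](c1ccccc1)(c1ccccc1)C(C)(C)C)/C(C)=C/C#C | intermediate
13 | (2R,3R,4E)-enynal (aldehyde of 12) | O=C[C@H](C)[C@@H](CC/C(C)=C/CO[Si](c1ccccc1)(c1ccccc1)C(C)(C)C)/C(C)=C/C#C | intermediate
14 | (E)-2-methylbut-2-enal (tiglic aldehyde) | C/C=C(\C)C=O | starting material
15 | tert-butyldimethyl[(2-methylbuta-1,3-dien-1-yl)oxy]silane (C1=C2 geometry not fixed) | C=CC(C)=CO[Si](C)(C)C(C)(C)C | intermediate
16 | (2E,5R,6R,7R,8E)-7-[(3E)-5-silyloxy-3-methylpent-3-en-1-yl]-5-hydroxy-2,6,8-trimethylundeca-2,8-dien-10-ynal | O=C/C(C)=C/C[C@@H](O)[C@H](C)[C@@H](CC/C(C)=C/CO[Si](c1ccccc1)(c1ccccc1)C(C)(C)C)/C(C)=C/C#C | intermediate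
17 | (2E,5R,6R,7R,8E)-7-[(3E)-5-silyloxy-3-methylpent-3-en-1-yl]-5-hydroxy-2,6,8-trimethylundeca-2,8,10-trienal | O=C/C(C)=C/C[C@@H](O)[C@H](C)[C@@H](CC/C(C)=C/CO[Si](c1ccccc1)(c1ccccc1)C(C)(C)C)/C(C)=C/C=C | intermediate
18 | (4S,5S,7R,8R,9R,10S) trans-fused Diels–Alder adduct, 4-formyl, 7-hydroxy, C1=C2 | CC(C)(C)[Si](c1ccccc1)(c1ccccc1)OC/C=C(\C)CC[C@@H]1[C@@H](C)[C@H](O)C[C@@H]2[C@@](C)(C=O)CC=C[C@@]12C | intermediate
19 | tosylhydrazone of 18 | CC(C)(C)[Si](c1ccccc1)(c1ccccc1)OC/C=C(\C)CC[C@@H]1[C@@H](C)[C@H](O)C[C@@H]2[C@@](C)(C=NNS(=O)(=O)c3ccc(C)cc3)CC=C[C@@]12C | intermediate (not isolated)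
20 | (5R,7R,8R,9R,10S) gem-dimethyl diene alcohol (C1=C2, C13=C14) | CC(C)(C)[Si](c1ccccc1)(c1ccccc1)OC/C=C(\C)CC[C@@H]1[C@@H](C)[C@H](O)C[C@@H]2C(C)(C)CC=C[C@@]12C | intermediate
21 | (5R,7R,8R,9R,10S)-15-silyloxy-ent-labd-13E-en-7-ol | CC(C)(C)[Si](c1ccccc1)(c1ccccc1)OC/C=C(\C)CC[C@@H]1[C@@H](C)[C@H](O)C[C@@H]2C(C)(C)CCC[C@@]12C | intermediate
22 | (5R,8R,9R,10S)-15-silyloxy-ent-labd-13E-en-7-one | CC(C)(C)[Si](c1ccccc1)(c1ccccc1)OC/C=C(\C)CC[C@@H]1[C@@H](C)C(=O)C[C@@H]2C(C)(C)CCC[C@@]12C | intermediate
23 | (5R,9S,10R) C7=C8 trimethylsilyl enol ether of 22 | CC(C)(C)[Si](c1ccccc1)(c1ccccc1)OC/C=C(\C)CC[C@@H]1C(C)=C(O[Si](C)(C)C)C[C@@H]2C(C)(C)CCC[C@@]12C | intermediate (not isolated)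
24 | (5R,9S,10R) C7=C8 enol triflate | CC(C)(C)[Si](c1ccccc1)(c1ccccc1)OC/C=C(\C)CC[C@@H]1C(C)=C(OS(=O)(=O)C(F)(F)F)C[C@@H]2C(C)(C)CCC[C@@]12C | intermediate
25 | (5R,9R,10R)-15-[tert-butyl(diphenyl)silyl]oxy-ent-labda-7,13E-diene | CC(C)(C)[Si](c1ccccc1)(c1ccccc1)OC/C=C(\C)CC[C@@H]1C(C)=CC[C@@H]2C(C)(C)CCC[C@@]12C | intermediate
26 | (5R,9R,10R)-ent-labda-7,13E-dien-15-ol | OC/C=C(\C)CC[C@@H]1C(C)=CC[C@@H]2C(C)(C)CCC[C@@]12C | intermediate
27 | (13S,14S)-13,14-epoxy-ent-labd-7-en-15-ol | OC[C@@H]1O[C@@]1(C)CC[C@@H]2C(C)=CC[C@@H]3C(C)(C)CCC[C@@]23C | intermediate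
28 | (13S,14R)-14,15-epoxy-ent-labd-7-en-13-ol | C1O[C@H]1[C@@](C)(O)CC[C@@H]2C(C)=CC[C@@H]3C(C)(C)CCC[C@@]23C | intermediate (not isolated)
29 | (13S,14R)-ent-labd-7-ene-13,14,15-triol | OC[C@@H](O)[C@@](C)(O)CC[C@@H]1C(C)=CC[C@@H]2C(C)(C)CCC[C@@]12C | intermediate
30 | (5R,9R,10R,13S,14R)-ent-labd-7-ene-13,14,15-triol 14,15-diacetate | CC(=O)OC[C@@H](OC(C)=O)[C@@](C)(O)CC[C@@H]1C(C)=CC[C@@H]2C(C)(C)CCC[C@@]12C | target

**Step count**

Total: 20 steps. Longest linear sequence: 19 steps (steps 1–7 and 9–20; step 8 prepares the aldol partner).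

**Steps most likely to fail**

Step 11 (Diels–Alder). The Lewis acid may consume the hydroxy trienal by ionization or by Prins-type attack of the diene on the activated aldehyde, and the aluminium alkoxide at C7 may erode endo or facial control. The fallback masks the hydroxyl and gives up Lewis-acid activation; it sets out from 17 and returns at 18. Compound 17 is silylated (Et3SiCl, imidazole, DMF) to the triethylsilyl ether F1. Heating F1 in toluene with BHT at about 130 °C should effect the purely thermal intramolecular cycloaddition through the same chair tether to the silyl-protected adduct F2. PPTS in MeOH then removes the triethylsilyl group, leaving the tert-butyldiphenylsilyl ether in place, and gives 18.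

Step 15 (enol triflate). Enolization may be incompletely regioselective, and any enolate toward C6 would be carried through as the C6=C7 alkene. The fallback forms the alkene by anti-elimination of an alcohol instead; it sets out from 22 and returns at 25. LiBH(s-Bu)3 in THF at −78 °C should reduce 22 from the equatorial side to the axial 7-alcohol F3 (the C7 epimer of 21). POCl3 in pyridine then eliminates the derived dichlorophosphate with the anti-periplanar axial H8, which should favour the trisubstituted C7=C8 alkene and give 25 directly.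

Step 5 (Ireland–Claisen). Control of ketene acetal geometry may be insufficient, which would erode the syn C8/C9 relationship that the cycloaddition relies on, and rearrangement through the silylalkyne may compete. The fallback builds the same bond by an aldehyde-forming Claisen rearrangement of a propenyl ether; it sets out from 6 and returns at 13, bypassing steps 5–7. Compound 6 is O-allylated (NaH, allyl bromide, THF) to the allyl ether F4. [Ir(PCy3)3]BPh4 in CH2Cl2 should isomerize the unsubstituted allyl group to the (E)-prop-1-enyl ether F5, which on warming to about 60 °C rearranges through a chair (methyl and alkynyl equatorial) to the silylalkynyl aldehyde F6. AgNO3 (cat.) in aqueous acetone removes the alkynyl silyl group and gives 13.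

Further compounds
F1 | step 11 | triethylsilyl ether of 17 | O=C/C(C)=C/C[C@@H](O[Si](CC)(CC)CC)[C@H](C)[C@@H](CC/C(C)=C/CO[Si](c1ccccc1)(c1ccccc1)C(C)(C)C)/C(C)=C/C=C
F2 | step 11 | triethylsilyl ether of 18 | CC(C)(C)[Si](c1ccccc1)(c1ccccc1)OC/C=C(\C)CC[C@@H]1[C@@H](C)[C@H](O[Si](CC)(CC)CC)C[C@@H]2[C@@](C)(C=O)CC=C[C@@]12C
F3 | step 15 | (5R,7S,8R,9R,10S)-15-silyloxy-ent-labd-13E-en-7-ol (axial 7-alcohol) | CC(C)(C)[Si](c1ccccc1)(c1ccccc1)OC/C=C(\C)CC[C@@H]1[C@@H](C)[C@@H](O)C[C@@H]2C(C)(C)CCC[C@@]12C
F4 | step 5 | (3S)-allyl ether of 6 | C=CCO[C@H](C#C[Si](C)(C)C)/C(C)=C/CC/C(C)=C/CO[Si](c1ccccc1)(c1ccccc1)C(C)(C)C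
F5 | step 5 | (3S)-(E)-prop-1-enyl ether of 6 | C/C=C/O[C@H](C#C[Si](C)(C)C)/C(C)=C/CC/C(C)=C/CO[Si](c1ccccc1)(c1ccccc1)C(C)(C)C
F6 | step 5 | (2R,3R,4E)-7-(trimethylsilyl) analogue of aldehyde 13 | O=C[C@H](C)[C@@H](CC/C(C)=C/CO[Si](c1ccccc1)(c1ccccc1)C(C)(C)C)/C(C)=C/C#C[Si](C)(C)C
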